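**Retrosynthetic overview**

1. The target is the (1S,3aR,4S,6aR)-1,4-diaryl-tetrahydro-1H,3H-furo[3,4-c]furan; it is traced back over debenzylation and deoxygenation at C6 to a cis-fused C6 lactol.
2. Enabling feature: C1 (the guaiacyl-bearing carbon, bonded to O2) is an aldehyde-level carbon, and C6 on the neighbouring C6a is one too in the lactol. The C1–C6a bond is therefore an aldol bond between an aryl oxocarbenium ion C1=O2 and the enol of C6, and O2 and the C6 oxygen can be the two oxygens of one acetal.
3. Key disconnection: the ring C1–O2–C3–C3a–C6a is made by contraction of a seven-membered vinyl acetal (a 2-aryl-4,5-dihydro-1,3-dioxepine). Its C7 and O1 leave the ring as the C6 formyl group, which the C4 carbinol then captures as the second ring (O5–C6 bond).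
4. The vinyl acetal comes from asymmetric double-bond migration in its 4,7-dihydro isomer (sets C3a), made by acetalisation of O-benzylvanillin with a 2-substituted cis-butenediol. That diol comes from a three-component nickel-catalysed reductive coupling of the second aryl aldehyde, a butynediol ether and a silane (sets C4).
5. Ring order: dioxepine (7) → guaiacyl tetrahydrofuran (5, by contraction) → second tetrahydrofuran (lactol, then CH2).

Key step: step 6

Remark: the sense of induction of the two chiral catalysts (steps 3 and 5) is not assigned here; in each case the ligand antipode is taken to be the one that leads to the configuration drawn.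
Remark: the carbinol centre keeps its spatial arrangement throughout; its descriptor changes from R (while its carbon neighbour is sp2) to S (after step 5) only because the ranking of its neighbours changes.

**Step 1**
Reactants: 1 3-hydroxy-4,5-dimethoxybenzaldehyde
Product: 2 3-(benzyloxy)-4,5-dimethoxybenzaldehyde
Conditions: BnBr, K2CO3, DMF, rt
Reagents that add atoms: benzyl bromide, BrCc1ccccc1
Why: Williamson ether synthesis (SN2 of the phenoxide on benzyl bromide) that masks the phenol for all later organometallic and Lewis acid steps; no stereocentre is formed.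

**Step 2**
Reactants: 3 but-2-yne-1,4-diol
Product: 4 1,4-bis(trimethylsilyloxy)but-2-yne
Conditions: TMSCl, Et3N, CH2Cl2, 0 °C to rt
Reagents that add atoms: chlorotrimethylsilane, C[Si](C)(C)Cl
Why: O-silylation gives propargylic ethers that should tolerate the low-valent nickel catalyst of step 3 and can be removed again by mild methanolysis without touching a secondary triethylsilyl ether.

**Step 3**
Reactants: 2 3-(benzyloxy)-4,5-dimethoxybenzaldehyde; 4 1,4-bis(trimethylsilyloxy)but-2-yne
Product: 6 (E)-2-[(R)-[3-(benzyloxy)-4,5-dimethoxyphenyl](triethylsilyloxy)methyl]but-2-ene-1,4-diol, via tris-silyl ether 5 (not isolated)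
Conditions: Ni(cod)2 (10 mol %), chiral C2-symmetric imidazolinium tetrafluoroborate (4,5-diphenyl backbone, ortho-substituted N-aryl groups; 10 mol %), KOtBu (10 mol %), Et3SiH, THF, rt; then K2CO3, MeOH, 0 °C
Reagents that add atoms: triethylsilane, CC[SiH](CC)CC
Why: Nickel-catalysed three-component aldehyde–alkyne reductive coupling: oxidative cyclisation on zerovalent nickel gives an oxanickelacyclopentene, the silane cleaves its Ni–O bond and C–H reductive elimination follows, so C and H add syn (E alkene, the two CH2O arms cis) and the carbinol appears directly as its triethylsilyl ether with its configuration set by the chiral carbene ligand; K2CO3/MeOH then cleaves only the two primary trimethylsilyl ethers.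

**Step 4**
Reactants: 6 (E)-2-[(R)-[3-(benzyloxy)-4,5-dimethoxyphenyl](triethylsilyloxy)methyl]but-2-ene-1,4-diol; 7 4-(benzyloxy)-3-methoxybenzaldehyde
Product: 9 2-[4-(benzyloxy)-3-methoxyphenyl]-5-[(R)-[3-(benzyloxy)-4,5-dimethoxyphenyl](triethylsilyloxy)methyl]-4,7-dihydro-1,3-dioxepine (both C2 epimers), via dimethyl acetal 8 (not isolated)
Conditions: 7, HC(OMe)3, PPTS (cat.), MeOH, rt, evaporate; then 6, PPTS (cat.), 5 Å MS, CH2Cl2, rt
Reagents that add atoms: none
Why: Acid-catalysed transacetalisation in which the cis-disposed CH2OH groups close the seven-membered acetal while the silylated secondary oxygen cannot compete for a six-membered acetal; the acetal carbon forms as both epimers, which is inconsequential because it becomes planar in step 6.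

**Step 5**
Reactants: 9 2-[4-(benzyloxy)-3-methoxyphenyl]-5-[(R)-[3-(benzyloxy)-4,5-dimethoxyphenyl](triethylsilyloxy)methyl]-4,7-dihydro-1,3-dioxepine
Product: 10 (5R)-2-[4-(benzyloxy)-3-methoxyphenyl]-5-[(S)-[3-(benzyloxy)-4,5-dimethoxyphenyl](triethylsilyloxy)methyl]-4,5-dihydro-1,3-dioxepine (both C2 epimers)
Conditions: NiBr2[(R,R)-Me-DuPHOS] or its antipode (5 mol %), LiBHEt3 (5 mol %), THF, −40 °C to rt
Reagents that add atoms: none
Why: Asymmetric nickel hydride-catalysed double-bond migration (hydrometalation/β-hydride elimination, allyl ether to enol ether), a reaction type known for 5-alkyl-4,7-dihydro-1,3-dioxepines: H is delivered to C5 and nickel to the less substituted C6, β-hydride elimination from C7 gives the vinyl acetal, and the new C5 centre is set by ligand-controlled face selection.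

**Step 6**
Reactants: 10 (5R)-2-[4-(benzyloxy)-3-methoxyphenyl]-5-[(S)-[3-(benzyloxy)-4,5-dimethoxyphenyl](triethylsilyloxy)methyl]-4,5-dihydro-1,3-dioxepine
Product: 14 (3S,3aR,6S,6aS)-6-[4-(benzyloxy)-3-methoxyphenyl]-3-[3-(benzyloxy)-4,5-dimethoxyphenyl]tetrahydro-1H,3H-furo[3,4-c]furan-1-ol (lactol; both anomers), via kinetic silyl ether aldehyde 11 (not isolated), via kinetic hydroxy aldehyde 12 (not isolated), via epimerised hydroxy aldehyde 13 (not isolated)
Conditions: TMSOTf (0.2 equiv), 2,6-di-tert-butyl-4-methylpyridine (0.3 equiv), CH2Cl2, −78 °C; then Bu4NF (2 equiv, THF), −78 to 0 °C; then DBU (1 equiv), rt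
Reagents that add atoms: none
Why: The silyl triflate ionises the acetal C2–O1 bond, releasing the (Z)-enolate of C7 and leaving an aryl-stabilised (E)-oxocarbenium ion on O3, and the tethered ion pair recombines at carbon (C6 to C2), the Lewis acid-mediated ring contraction of 4,5-dihydro-1,3-dioxepines to tetrahydrofuran-3-carbaldehydes (a 1,3 O-to-C shift of Petasis–Ferrier type, in effect an intramolecular Mukaiyama aldol addition), so that the seven-membered ring loses O1 and C7 and becomes the guaiacyl-bearing tetrahydrofuran by a 5-(enolexo)-endo-trig closure. Under kinetic control at −78 °C the enolate is expected to add in the compact synclinal mode (formyl cis to aryl) and, because allylic 1,3-strain with the Z-enolate oxygen turns the C5 hydrogen into the enolate plane, on the face opposite to the C5 side chain, so the single C5 centre fixes the new aryl-bearing centre trans to the side chain, while the acetal epimers converge because C2 is planar in the ion pair. Fluoride then frees the carbinol and DBU epimerises the formyl-bearing centre through its enolate (loss of the ring oxygen from this enolate would be the reverse of a 5-endo-trig addition and should not compete); only the epimer with the formyl group cis to the carbinol chain can close, by 5-exo-trig hemiacetalisation, to the cis-fused lactol, which drains the equilibrium. The step needs C–C bond formation that is kinetic and is not reversed (a retro-aldol return to the ion pair would scramble the aryl-bearing centre), which the low temperature, the substoichiometric Lewis acid, the buffered medium and the cold fluoride quench are meant to secure; attack of the carbinol oxygen on the oxocarbenium ion is excluded by the silyl ether.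

**Step 7**
Reactants: 14 (3S,3aR,6S,6aS)-6-[4-(benzyloxy)-3-methoxyphenyl]-3-[3-(benzyloxy)-4,5-dimethoxyphenyl]tetrahydro-1H,3H-furo[3,4-c]furan-1-ol
Product: 15 (1S,3aR,4S,6aR)-1-[4-(benzyloxy)-3-methoxyphenyl]-4-[3-(benzyloxy)-4,5-dimethoxyphenyl]tetrahydro-1H,3H-furo[3,4-c]furan
Conditions: Et3SiH, BF3·OEt2, CH2Cl2, −78 to −40 °C
Reagents that add atoms: none
Why: Ionic hydrogenation of the lactol: BF3 ionises the anomeric hydroxyl to the bicyclic oxocarbenium ion, which the silane reduces to CH2 (no stereocentre is created, both anomers converge), and at this temperature the two benzylic ring ethers should not ionise.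

**Step 8**
Reactants: 15 (1S,3aR,4S,6aR)-1-[4-(benzyloxy)-3-methoxyphenyl]-4-[3-(benzyloxy)-4,5-dimethoxyphenyl]tetrahydro-1H,3H-furo[3,4-c]furan
Product: 16 4-[(1S,3aR,4S,6aR)-4-(3-hydroxy-4,5-dimethoxyphenyl)tetrahydro-1H,3H-furo[3,4-c]furan-1-yl]-2-methoxyphenol
Conditions: H2 (1 atm), Pd/C, EtOAc, rt, stopped after uptake of two equivalents
Reagents that add atoms: none
Why: Hydrogenolysis of the two aryl benzyl ethers on palladium, which should be much faster than cleavage of the hindered ring benzylic C–O bonds, so that no stereocentre is touched if the reaction is stopped at full debenzylation.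

**Compound list**

1 | 3-hydroxy-4,5-dimethoxybenzaldehyde | O=Cc1cc(O)c(OC)c(OC)c1 | starting material
2 | 3-(benzyloxy)-4,5-dimethoxybenzaldehyde | O=Cc1cc(OCc2ccccc2)c(OC)c(OC)c1 | intermediate
3 | but-2-yne-1,4-diol | OCC#CCO | starting material
4 | 1,4-bis(trimethylsilyloxy)but-2-yne | C[Si](C)(C)OCC#CCO[Si](C)(C)C | intermediate
5 | (R,E)-1-[3-(benzyloxy)-4,5-dimethoxyphenyl]-1-(triethylsilyloxy)-4-(trimethylsilyloxy)-2-[(trimethylsilyloxy)methyl]but-2-ene | CC[Si](CC)(CC)O[C@@H](/C(CO[Si](C)(C)C)=C/CO[Si](C)(C)C)c1cc(OCc2ccccc2)c(OC)c(OC)c1 | intermediate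
6 | (E)-2-[(R)-[3-(benzyloxy)-4,5-dimethoxyphenyl](triethylsilyloxy)methyl]but-2-ene-1,4-diol | CC[Si](CC)(CC)O[C@@H](/C(CO)=C/CO)c1cc(OCc2ccccc2)c(OC)c(OC)c1 | intermediate
7 | 4-(benzyloxy)-3-methoxybenzaldehyde | COc1cc(C=O)ccc1OCc1ccccc1 | starting material
8 | 1-(benzyloxy)-4-(dimethoxymethyl)-2-methoxybenzene | COc1cc(C(OC)OC)ccc1OCc1ccccc1 | intermediate
9 | 2-[4-(benzyloxy)-3-methoxyphenyl]-5-[(R)-[3-(benzyloxy)-4,5-dimethoxyphenyl](triethylsilyloxy)methyl]-4,7-dihydro-1,3-dioxepine (C2 epimers) | COc1cc(C2OCC([C@H](O[Si](CC)(CC)CC)c3cc(OCc4ccccc4)c(OC)c(OC)c3)=CCO2)ccc1OCc1ccccc1 | intermediate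
10 | (5R)-2-[4-(benzyloxy)-3-methoxyphenyl]-5-[(S)-[3-(benzyloxy)-4,5-dimethoxyphenyl](triethylsilyloxy)methyl]-4,5-dihydro-1,3-dioxepine (C2 epimers) | COc1cc(C2OC[C@H]([C@H](O[Si](CC)(CC)CC)c3cc(OCc4ccccc4)c(OC)c(OC)c3)C=CO2)ccc1OCc1ccccc1 | intermediate
11 | (2S,3R,4R)-2-[4-(benzyloxy)-3-methoxyphenyl]-4-[(S)-[3-(benzyloxy)-4,5-dimethoxyphenyl](triethylsilyloxy)methyl]tetrahydrofuran-3-carbaldehyde (2,3-cis-3,4-trans) | COc1cc([C@H]2OC[C@H]([C@H](O[Si](CC)(CC)CC)c3cc(OCc4ccccc4)c(OC)c(OC)c3)[C@H]2C=O)ccc1OCc1ccccc1 | intermediate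
12 | (2S,3R,4R)-2-[4-(benzyloxy)-3-methoxyphenyl]-4-[(S)-[3-(benzyloxy)-4,5-dimethoxyphenyl](hydroxy)methyl]tetrahydrofuran-3-carbaldehyde (2,3-cis-3,4-trans) | COc1cc([C@H]2OC[C@H]([C@H](O)c3cc(OCc4ccccc4)c(OC)c(OC)c3)[C@H]2C=O)ccc1OCc1ccccc1 | intermediate
13 | (2S,3S,4R)-2-[4-(benzyloxy)-3-methoxyphenyl]-4-[(S)-[3-(benzyloxy)-4,5-dimethoxyphenyl](hydroxy)methyl]tetrahydrofuran-3-carbaldehyde (2,3-trans-3,4-cis) | COc1cc([C@H]2OC[C@H]([C@H](O)c3cc(OCc4ccccc4)c(OC)c(OC)c3)[C@@H]2C=O)ccc1OCc1ccccc1 | intermediate
14 | (3S,3aR,6S,6aS)-6-[4-(benzyloxy)-3-methoxyphenyl]-3-[3-(benzyloxy)-4,5-dimethoxyphenyl]tetrahydro-1H,3H-furo[3,4-c]furan-1-ol (both anomers) | COc1cc([C@H]2OC[C@H]3[C@@H]2C(O)O[C@@H]3c2cc(OCc3ccccc3)c(OC)c(OC)c2)ccc1OCc1ccccc1 | intermediate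
15 | (1S,3aR,4S,6aR)-1-[4-(benzyloxy)-3-methoxyphenyl]-4-[3-(benzyloxy)-4,5-dimethoxyphenyl]tetrahydro-1H,3H-furo[3,4-c]furan | COc1cc([C@H]2OC[C@H]3[C@@H]2CO[C@@H]3c2cc(OCc3ccccc3)c(OC)c(OC)c2)ccc1OCc1ccccc1 | intermediate
16 | 4-[(1S,3aR,4S,6aR)-4-(3-hydroxy-4,5-dimethoxyphenyl)tetrahydro-1H,3H-furo[3,4-c]furan-1-yl]-2-methoxyphenol | COc1cc([C@H]2OC[C@H]3[C@@H]2CO[C@@H]3c2cc(O)c(OC)c(OC)c2)ccc1O | target

**Step count**

Total: 8 steps. Longest linear sequence: 7 steps (steps 1, 3, 4, 5, 6, 7, 8).

**Three steps most likely to fail**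

Step 5. What may go wrong: hydride is delivered to C5 with poor facial selectivity because the resident carbinol centre and the epimeric acetal carbon oppose the chiral nickel hydride, or the double bond migrates toward the carbinol carbon instead of toward the ring oxygen. Fallback (sets out from 2 and 7, comes back at 10): C5 and the carbinol centre are set together by an iridium-catalysed transfer-hydrogenative anti-(hydroxymethyl)allylation of 2 with 4,7-dihydro-1,3-dioxepin-2-one ([Ir(cod)Cl]2, (R)- or (S)-SEGPHOS, 4-cyano-3-nitrobenzoic acid, Cs2CO3, 2-propanol, THF, 90 °C), which should give the anti diol (1S,2R)-1-[3-(benzyloxy)-4,5-dimethoxyphenyl]-2-ethenylpropane-1,3-diol F1. Silylation (TESCl, imidazole, DMF) to the bis(triethylsilyl) ether F2 and selective methanolysis of the primary silyl ether (PPTS, MeOH, 0 °C) give the primary alcohol (2R,3S)-3-[3-(benzyloxy)-4,5-dimethoxyphenyl]-2-ethenyl-3-(triethylsilyloxy)propan-1-ol F3. In parallel 7 is condensed with 2-bromoethanol (TsOH, toluene, azeotropic removal of water) to 1-(benzyloxy)-4-[bis(2-bromoethoxy)methyl]-2-methoxybenzene F4, which is transacetalised with F3 (PPTS, CH2Cl2, excess F4) to the mixed 2-bromoethyl acetal F5. KOtBu (THF, 0 °C) eliminates HBr to the mixed vinyl acetal F6, and ring-closing metathesis between the vinyl ether and the C-vinyl group (second-generation Grubbs catalyst, toluene, 70 °C) closes the seven-membered enol ether, which is 10.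

Step 6. What may go wrong: the C–C bond forms with the wrong topology (antiperiplanar instead of synclinal addition, or memory of the acetal configuration in a tight ion pair), or it is reversed before the quench, so that after epimerisation the aryl-bearing centre ends up cis to the side chain. Fallback (sets out from 10, comes back at 14): the silyl ether is removed first (Bu4NF, THF, 0 °C) to give the carbinol (5R)-2-[4-(benzyloxy)-3-methoxyphenyl]-5-[(S)-[3-(benzyloxy)-4,5-dimethoxyphenyl](hydroxy)methyl]-4,5-dihydro-1,3-dioxepine F7. The same seven-to-five contraction is then run under chelate control with Me2AlCl (2.5 equiv, CH2Cl2, −78 °C), a usual promoter of vinyl acetal O-to-C rearrangements. The aluminium alkoxide of the carbinol can bridge to the enolate oxygen, which should hold the side chain cis to the nascent formyl group and place the bulky chelate anti to the oxocarbenium ion; the 2,3-trans-3,4-cis aldehyde would then form directly and collapse to the aluminium lactolate of 14 without a base-mediated epimerisation.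

Step 3. What may go wrong: insufficient differentiation of the aldehyde faces by the carbene–nickel catalyst, so that low enantiomeric purity is carried through the route, or direct hydrosilylation of the aldehyde outrunning the coupling. Fallback (sets out from 2 and 4, comes back at 5): hydroboration of 4 with Cy2BH (toluene, 0 °C to rt), boron-to-zinc exchange with Me2Zn (−78 °C) and addition of the alkenylzinc reagent to 2 under catalysis by (−)- or (+)-3-exo-morpholinoisoborneol (−10 °C) should give the allylic alcohol (R,E)-1-[3-(benzyloxy)-4,5-dimethoxyphenyl]-4-(trimethylsilyloxy)-2-[(trimethylsilyloxy)methyl]but-2-en-1-ol F8; the syn hydroboration secures the same E geometry. Silylation (TESCl, imidazole, DMF) converts F8 into 5, which is desilylated at the primary positions as in step 3.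

**Further compounds**

F1 | step 5 | (1S,2R)-1-[3-(benzyloxy)-4,5-dimethoxyphenyl]-2-ethenylpropane-1,3-diol | OC[C@@H](C=C)[C@H](O)c1cc(OCc2ccccc2)c(OC)c(OC)c1
F2 | step 5 | (1S,2R)-1-[3-(benzyloxy)-4,5-dimethoxyphenyl]-2-ethenyl-1,3-bis(triethylsilyloxy)propane | CC[Si](CC)(CC)OC[C@@H](C=C)[C@H](O[Si](CC)(CC)CC)c1cc(OCc2ccccc2)c(OC)c(OC)c1
F3 | step 5 | (2R,3S)-3-[3-(benzyloxy)-4,5-dimethoxyphenyl]-2-ethenyl-3-(triethylsilyloxy)propan-1-ol | OC[C@@H](C=C)[C@H](O[Si](CC)(CC)CC)c1cc(OCc2ccccc2)c(OC)c(OC)c1
F4 | step 5 | 1-(benzyloxy)-4-[bis(2-bromoethoxy)methyl]-2-methoxybenzene | COc1cc(C(OCCBr)OCCBr)ccc1OCc1ccccc1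
F5 | step 5 | mixed 2-bromoethyl acetal of 7 with F3 (both acetal epimers) | COc1cc(C(OCCBr)OC[C@@H](C=C)[C@H](O[Si](CC)(CC)CC)c2cc(OCc3ccccc3)c(OC)c(OC)c2)ccc1OCc1ccccc1
F6 | step 5 | mixed vinyl acetal of 7 with F3 (both acetal epimers) | COc1cc(C(OC=C)OC[C@@H](C=C)[C@H](O[Si](CC)(CC)CC)c2cc(OCc3ccccc3)c(OC)c(OC)c2)ccc1OCc1ccccc1
F7 | step 6 | (5R)-2-[4-(benzyloxy)-3-methoxyphenyl]-5-[(S)-[3-(benzyloxy)-4,5-dimethoxyphenyl](hydroxy)methyl]-4,5-dihydro-1,3-dioxepine (C2 epimers) | COc1cc(C2OC[C@H]([C@H](O)c3cc(OCc4ccccc4)c(OC)c(OC)c3)C=CO2)ccc1OCc1ccccc1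
F8 | step 3 | (R,E)-1-[3-(benzyloxy)-4,5-dimethoxyphenyl]-4-(trimethylsilyloxy)-2-[(trimethylsilyloxy)methyl]but-2-en-1-ol | O[C@@H](/C(CO[Si](C)(C)C)=C/CO[Si](C)(C)C)c1cc(OCc2ccccc2)c(OC)c(OC)c1
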